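**Strategy.** Labels: ring A (seven-membered) is C1 (ester carbinol), C2, C3 (methyl-bearing alkene carbon), C4, C5 (ketone) and the fusion carbons C6 and C10; ring B (five-membered) is C6–C10, with C9 the isopropyl carbinol. Ring A is opened at C3=C4 and detached at C5–C6 and C1–C10. Tracing the C9 carbinol back to a ketone makes C10 its α-carbon and C6 its β-carbon. Both fusion carbons can therefore receive their ring-A arms in one operation on 3-methylcyclopent-2-en-1-one: copper-catalysed enantioselective 1,4-addition of a 1-silylvinyl alane (masked C5 acyl) forms C5–C6, and a zirconium-enolate aldol with 3-methylbut-3-enal forms C1–C10, fixing C6, C10 and C1.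

Key step: step 4

**Remarks on the chemistry**
- Silicon substituent: the vinyl group carries benzyldimethylsilyl, not trimethylsilyl. Unveiling the C5 ketone by peracid epoxidation cannot be made selective beside the 2-methylallyl alkene, whereas a benzylsilane is oxidised at silicon (fluoride, then H2O2) without touching that alkene.
- Assumption: the chiral NHC ligand L (a diphenylethylenediamine-derived imidazolin-2-ylidene with an N-aryl sulfonate arm, used as its silver complex Ag2(L)2) is taken as the antipode that delivers the silylvinyl group to the enone face giving (S)-C6.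

**Route**

Step 1
Reactants: 1 benzylchlorodimethylsilane; 2 ethynylmagnesium bromide
Product: 3 benzyl(ethynyl)dimethylsilane
Conditions: 2 (0.5 M in THF, 1.2 equiv), THF, 0 °C → rt; aq NH4Cl; distillation
Reagents that add atoms: none
Why: Substitution at silicon by an alkynyl Grignard reagent (silylation of an acetylide) is fast with a chlorosilane, and the benzyl group is placed on silicon so that the later Tamao–Fleming oxidation can be triggered by fluoride.

Step 2
Reactants: 3 benzyl(ethynyl)dimethylsilane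
Product: 4 [1-(benzyldimethylsilyl)ethenyl]bis(2-methylpropyl)aluminium (THF solution, used directly)
Conditions: iBu2AlH (0.95 equiv), Ni(dppp)Cl2 (3 mol %), THF, 0 → 22 °C
Reagents that add atoms: diisobutylaluminium hydride, CC(C)C[AlH]CC(C)C
Why: Nickel-catalysed hydroalumination of a terminal alkyne with the bisphosphine complex Ni(dppp)Cl2 places aluminium on the internal, silicon-bearing carbon, and the slight excess of alkyne leaves no Al–H that could later reduce the enone or the aldehyde.

Step 3
Reactants: 5 3-methylbut-3-en-1-ol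
Product: 6 3-methylbut-3-enal (kept cold as a dried CH2Cl2 solution)
Conditions: Dess–Martin periodinane (1.1 equiv), CH2Cl2, 0 °C → rt; aq NaHCO3 wash; MgSO4, 4 Å sieves
Reagents that add atoms: none
Why: Dess–Martin oxidation of a primary alcohol stops at the aldehyde under neutral, non-basic conditions, which avoids migration of the β,γ-double bond into conjugation.

Step 4
Reactants: 7 3-methylcyclopent-2-en-1-one; 4 [1-(benzyldimethylsilyl)ethenyl]bis(2-methylpropyl)aluminium; 6 3-methylbut-3-enal
Product: 11 (2S,3S)-3-[1-(benzyldimethylsilyl)ethenyl]-2-[(1R)-1-hydroxy-3-methylbut-3-en-1-yl]-3-methylcyclopentan-1-one, via aluminium enolate 8 (not isolated), via lithium enolate 9 (not isolated), via zirconocene enolate 10 (not isolated)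
Conditions: Cu(OTf)2 (5 mol %), Ag2(L)2 (2.5 mol %), 4 (1.3 equiv), THF, −30 → 4 °C; MeLi (1.3 equiv), −78 °C; Cp2ZrCl2 (1.4 equiv), −78 → −40 °C; 6 (2 equiv), −78 °C; aq NH4Cl, aq potassium sodium tartrate
Reagents that add atoms: none
Why: The NHC–copper complex generated from Cu(OTf)2 and the silver carbene takes the 1-silylvinyl group from aluminium and adds it to C6 of the enone through a copper–alkene complex and a trivalent copper intermediate, whose reductive elimination leaves the C5–C6 bond and a regiodefined aluminium enolate; MeLi turns this into the lithium (aluminate) enolate, Cp2ZrCl2 into the chlorozirconocene enolate, and the latter adds through C10 to the aldehyde (C1–C10 bond). The closest known chemistry is the copper–NHC-catalysed enantioselective conjugate addition of silyl-substituted vinylaluminium reagents to β-substituted cyclic enones with aldol trapping of the enolate, joined to the syn-selective zirconium enolate aldol of cyclic ketones. No ring is closed. C6 is set by the chiral NHC ligand, which selects the enone face that receives the vinyl group; C10 is set by the new quaternary C6, because the aldehyde approaches the enolate anti to the large silylvinyl group and so places the C5 and C1 arms trans; C1 is set by the zirconium aldol transition state, which gives the syn aldol from the ring-locked E enolate. The step needs 1,4- over 1,2-addition, a single enolate regioisomer and no double-bond migration in the aldehyde; these are secured by the soft copper–vinyl species, by generating the C9–C10 enolate through the conjugate addition itself, and by the weakly basic zirconium enolate at −78 °C.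

Step 5
Reactants: 11 (2S,3S)-3-[1-(benzyldimethylsilyl)ethenyl]-2-[(1R)-1-hydroxy-3-methylbut-3-en-1-yl]-3-methylcyclopentan-1-one
Product: 12 (1R,2S,3S)-3-[1-(benzyldimethylsilyl)ethenyl]-2-[(1R)-1-hydroxy-3-methylbut-3-en-1-yl]-3-methyl-1-(propan-2-yl)cyclopentan-1-ol
Conditions: anhydrous CeCl3 (3.5 equiv), iPrMgCl (3.5 equiv), THF, −78 °C; then 11, −78 → 0 °C; aq NH4Cl
Reagents that add atoms: isopropylmagnesium chloride, CC(C)[Mg]Cl
Why: Organocerium 1,2-addition to a ketone: the weakly basic, oxophilic reagent should add to the hindered C9 carbonyl without enolisation, hydride transfer or retro-aldol cleavage, and it attacks the face opposite the C10 side chain (held on the upper face by chelation of the C1 alkoxide), so the new hydroxyl ends cis to the C1 arm and the C6 methyl, which is (R)-C9.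

Step 6
Reactants: 12 (1R,2S,3S)-3-[1-(benzyldimethylsilyl)ethenyl]-2-[(1R)-1-hydroxy-3-methylbut-3-en-1-yl]-3-methyl-1-(propan-2-yl)cyclopentan-1-ol
Product: 13 1-[(1S,2S,3R)-3-hydroxy-2-[(1R)-1-hydroxy-3-methylbut-3-en-1-yl]-1-methyl-3-(propan-2-yl)cyclopentyl]ethan-1-one
Conditions: Bu4NF (2.5 equiv), THF, 0 °C → rt; then KHCO3, 30% H2O2, MeOH/THF, rt → 40 °C
Reagents that add atoms: hydrogen peroxide, OO
Why: Tamao–Fleming oxidation of an alkenylsilane: fluoride removes the benzyl group from silicon as toluene, hydroperoxide then makes the vinyl carbon C5 migrate from silicon to oxygen, and the resulting silyl enol ether hydrolyses to the methyl ketone, a nucleophilic oxidation at silicon that leaves the 2-methylallyl alkene untouched.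

Step 7
Reactants: 13 1-[(1S,2S,3R)-3-hydroxy-2-[(1R)-1-hydroxy-3-methylbut-3-en-1-yl]-1-methyl-3-(propan-2-yl)cyclopentyl]ethan-1-one
Product: 16 1-[(1S,2S,3R)-3-hydroxy-2-[(1R)-1-hydroxy-3-methylbut-3-en-1-yl]-1-methyl-3-(propan-2-yl)cyclopentyl]prop-2-en-1-one, via Mannich base 14 (not isolated), via trimethylammonium iodide 15 (not isolated)
Conditions: LiN(SiMe3)2 (3.3 equiv), THF, −78 °C; Me2N=CH2 iodide (4 equiv), −78 °C → rt; aq NH4Cl; MeI, CH2Cl2, rt; aq NaHCO3, CH2Cl2, rt
Reagents that add atoms: N,N-dimethylmethyleneiminium iodide (Eschenmoser's salt), C=[N+](C)C.[I-]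
Why: Mannich methylenation: the ketone can enolise only toward its methyl group C4 because C6 is quaternary, the lithium enolate is aminomethylated by the iminium salt, and N-methylation followed by mild-base E1cB loss of trimethylamine gives the vinyl ketone.

Step 8
Reactants: 16 1-[(1S,2S,3R)-3-hydroxy-2-[(1R)-1-hydroxy-3-methylbut-3-en-1-yl]-1-methyl-3-(propan-2-yl)cyclopentyl]prop-2-en-1-one
Product: 17 (3R,3aS,4R,8aS)-3,4-dihydroxy-6,8a-dimethyl-3-(propan-2-yl)-2,3,3a,4,5,8a-hexahydroazulen-8(1H)-one
Conditions: second-generation Grubbs catalyst RuCl2(=CHPh)(H2IMes)(PCy3) (10 mol %), toluene (2 mM), 80 °C, argon sparge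
Reagents that add atoms: none
Why: Ring-closing metathesis joins the acryloyl carbon C4 to the 1,1-disubstituted alkene carbon C3 with loss of ethene and closes seven-membered ring A as the trisubstituted enone; the trans arms on the cyclopentane reach each other without strain and free hydroxyls are tolerated by the ruthenium carbene.

Step 9
Reactants: 18 vanillic acid (4-hydroxy-3-methoxybenzoic acid)
Product: 20 4-[(tert-butyldimethylsilyl)oxy]-3-methoxybenzoic acid, via bis-silylated vanillate 19 (not isolated)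
Conditions: TBSCl (2.3 equiv), imidazole (5 equiv), DMF, rt; then AcOH/THF/H2O, rt
Reagents that add atoms: tert-butyldimethylsilyl chloride, CC(C)(C)[Si](C)(C)Cl
Why: Silyl ether formation on phenol and acid followed by selective hydrolysis of the much more labile silyl ester leaves the aryl silyl ether, which blocks self-acylation of the phenol in the coupling.

Step 10
Reactants: 17 (3R,3aS,4R,8aS)-3,4-dihydroxy-6,8a-dimethyl-3-(propan-2-yl)-2,3,3a,4,5,8a-hexahydroazulen-8(1H)-one; 20 4-[(tert-butyldimethylsilyl)oxy]-3-methoxybenzoic acid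
Product: 21 (3R,3aS,4R,8aS)-3-hydroxy-6,8a-dimethyl-8-oxo-3-(propan-2-yl)-1,2,3,3a,4,5,8,8a-octahydroazulen-4-yl 4-[(tert-butyldimethylsilyl)oxy]-3-methoxybenzoate
Conditions: 20 (1.5 equiv), EDCI·HCl (2 equiv), DMAP (1 equiv), CH2Cl2, 0 °C → rt
Reagents that add atoms: none
Why: Steglich esterification (carbodiimide activation with DMAP acyl transfer) acylates the secondary C1 hydroxyl in preference to the tertiary C9 hydroxyl, and C1 keeps its configuration because its C–O bond is not broken.

Step 11
Reactants: 21 (3R,3aS,4R,8aS)-3-hydroxy-6,8a-dimethyl-8-oxo-3-(propan-2-yl)-1,2,3,3a,4,5,8,8a-octahydroazulen-4-yl 4-[(tert-butyldimethylsilyl)oxy]-3-methoxybenzoate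
Product: 22 (3R,3aS,4R,8aS)-3-hydroxy-6,8a-dimethyl-8-oxo-3-(propan-2-yl)-1,2,3,3a,4,5,8,8a-octahydroazulen-4-yl 4-hydroxy-3-methoxybenzoate (target)
Conditions: Bu4NF (1.2 equiv), AcOH (1.5 equiv), THF, 0 °C
Reagents that add atoms: none
Why: Fluoride-mediated desilylation of an aryl silyl ether is fast, and the acetic acid buffer keeps the medium non-basic so that the ester is not lost by vinylogous elimination from the enone.

**Compound list**

1 | benzylchlorodimethylsilane | C[Si](C)(Cl)Cc1ccccc1 | starting material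
2 | ethynylmagnesium bromide | C#C[Mg]Br | starting material
3 | benzyl(ethynyl)dimethylsilane | C#C[Si](C)(C)Cc1ccccc1 | intermediate
4 | [1-(benzyldimethylsilyl)ethenyl]bis(2-methylpropyl)aluminium | C=C([Si](C)(C)Cc1ccccc1)[Al](CC(C)C)CC(C)C | intermediate
5 | 3-methylbut-3-en-1-ol | CC(=C)CCO | starting material
6 | 3-methylbut-3-enal | CC(=C)CC=O | intermediate
7 | 3-methylcyclopent-2-en-1-one | CC1=CC(=O)CC1 | starting material
8 | bis(2-methylpropyl)aluminium (3S)-3-[1-(benzyldimethylsilyl)ethenyl]-3-methylcyclopent-1-en-1-olate | C=C([Si](C)(C)Cc1ccccc1)[C@@]2(C)CCC(O[Al](CC(C)C)CC(C)C)=C2 | intermediate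
9 | lithium (3S)-3-[1-(benzyldimethylsilyl)ethenyl]-3-methylcyclopent-1-en-1-olate (aluminate-associated) | C=C([Si](C)(C)Cc1ccccc1)[C@@]2(C)CCC(O[Li])=C2 | intermediate
10 | chlorobis(cyclopentadienyl)zirconium (3S)-3-[1-(benzyldimethylsilyl)ethenyl]-3-methylcyclopent-1-en-1-olate | C=C([Si](C)(C)Cc1ccccc1)[C@@]2(C)CCC(O[Zr](Cl)(C3C=CC=C3)C3C=CC=C3)=C2 | intermediate
11 | (2S,3S)-3-[1-(benzyldimethylsilyl)ethenyl]-2-[(1R)-1-hydroxy-3-methylbut-3-en-1-yl]-3-methylcyclopentan-1-one | C=C([Si](C)(C)Cc1ccccc1)[C@@]2(C)CCC(=O)[C@@H]2[C@H](O)CC(C)=C | intermediate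
12 | (1R,2S,3S)-3-[1-(benzyldimethylsilyl)ethenyl]-2-[(1R)-1-hydroxy-3-methylbut-3-en-1-yl]-3-methyl-1-(propan-2-yl)cyclopentan-1-ol | C=C([Si](C)(C)Cc1ccccc1)[C@@]2(C)CC[C@@](O)(C(C)C)[C@@H]2[C@H](O)CC(C)=C | intermediate
13 | 1-[(1S,2S,3R)-3-hydroxy-2-[(1R)-1-hydroxy-3-methylbut-3-en-1-yl]-1-methyl-3-(propan-2-yl)cyclopentyl]ethan-1-one | CC(=O)[C@@]1(C)CC[C@@](O)(C(C)C)[C@@H]1[C@H](O)CC(C)=C | intermediate
14 | 3-(dimethylamino)-1-[(1S,2S,3R)-3-hydroxy-2-[(1R)-1-hydroxy-3-methylbut-3-en-1-yl]-1-methyl-3-(propan-2-yl)cyclopentyl]propan-1-one | CN(C)CCC(=O)[C@@]1(C)CC[C@@](O)(C(C)C)[C@@H]1[C@H](O)CC(C)=C | intermediate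
15 | N,N,N-trimethyl-3-oxo-3-[(1S,2S,3R)-3-hydroxy-2-[(1R)-1-hydroxy-3-methylbut-3-en-1-yl]-1-methyl-3-(propan-2-yl)cyclopentyl]propan-1-aminium iodide | C[N+](C)(C)CCC(=O)[C@@]1(C)CC[C@@](O)(C(C)C)[C@@H]1[C@H](O)CC(C)=C.[I-] | intermediate
16 | 1-[(1S,2S,3R)-3-hydroxy-2-[(1R)-1-hydroxy-3-methylbut-3-en-1-yl]-1-methyl-3-(propan-2-yl)cyclopentyl]prop-2-en-1-one | C=CC(=O)[C@@]1(C)CC[C@@](O)(C(C)C)[C@@H]1[C@H](O)CC(C)=C | intermediate
17 | (3R,3aS,4R,8aS)-3,4-dihydroxy-6,8a-dimethyl-3-(propan-2-yl)-2,3,3a,4,5,8a-hexahydroazulen-8(1H)-one | O[C@@H]1CC(C)=CC(=O)[C@@]2(C)CC[C@@](O)(C(C)C)[C@H]12 | intermediate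
18 | vanillic acid (4-hydroxy-3-methoxybenzoic acid) | COc1cc(C(=O)O)ccc1O | starting material
19 | tert-butyldimethylsilyl 4-[(tert-butyldimethylsilyl)oxy]-3-methoxybenzoate | COc1cc(C(=O)O[Si](C)(C)C(C)(C)C)ccc1O[Si](C)(C)C(C)(C)C | intermediate
20 | 4-[(tert-butyldimethylsilyl)oxy]-3-methoxybenzoic acid | COc1cc(C(=O)O)ccc1O[Si](C)(C)C(C)(C)C | intermediate
21 | (3R,3aS,4R,8aS)-3-hydroxy-6,8a-dimethyl-8-oxo-3-(propan-2-yl)-1,2,3,3a,4,5,8,8a-octahydroazulen-4-yl 4-[(tert-butyldimethylsilyl)oxy]-3-methoxybenzoate | COc1cc(C(=O)O[C@@H]2CC(C)=CC(=O)[C@@]3(C)CC[C@@](O)(C(C)C)[C@H]23)ccc1O[Si](C)(C)C(C)(C)C | intermediate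
22 | (3R,3aS,4R,8aS)-3-hydroxy-6,8a-dimethyl-8-oxo-3-(propan-2-yl)-1,2,3,3a,4,5,8,8a-octahydroazulen-4-yl 4-hydroxy-3-methoxybenzoate | COc1cc(C(=O)O[C@@H]2CC(C)=CC(=O)[C@@]3(C)CC[C@@](O)(C(C)C)[C@H]23)ccc1O | target

**Step count.** Total: 11 steps. Longest linear sequence: 9 steps (steps 1, 2, 4, 5, 6, 7, 8, 10, 11).

**Steps most likely to fail**

1. Step 4. The enolate may pass incompletely from aluminium to zirconium, which would erode the syn selectivity at C1. The excess alanate may also consume the aldehyde, or the aldehyde double bond may move into conjugation before the aldol. The fallback sets out from 7 and 4 and separates the two bond formations. The conjugate addition is run alone and the aluminium enolate 8 is trapped with Me3SiOTf/Et3N as the silyl enol ether {[(3S)-3-[1-(benzyldimethylsilyl)ethenyl]-3-methylcyclopent-1-en-1-yl]oxy}trimethylsilane F1, which is purified. MeLi (THF, 0 °C) then regenerates the lithium enolate 9 free of aluminium species, Cp2ZrCl2 gives 10, and aldehyde 6 is added at −78 °C. The fallback comes back to the route at 11.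

2. Step 5. The metal aldolate may undergo retro-aldol cleavage, the ketone may be enolised or reduced by hydride transfer, or the reagent may attack the wrong face of C9. The fallback sets out from 11 and removes the aldolate from the problem. Et3SiCl/imidazole (DMF) gives the silyl ether (2S,3S)-3-[1-(benzyldimethylsilyl)ethenyl]-3-methyl-2-{(1R)-3-methyl-1-[(triethylsilyl)oxy]but-3-en-1-yl}cyclopentan-1-one F2, whose bulky silyloxy arm shields the upper face more strongly. Isopropyllithium/CeCl3 (THF, −78 °C) then gives (1R,2S,3S)-3-[1-(benzyldimethylsilyl)ethenyl]-3-methyl-2-{(1R)-3-methyl-1-[(triethylsilyl)oxy]but-3-en-1-yl}-1-(propan-2-yl)cyclopentan-1-ol F3. F3 is taken into the conditions of step 6, where Bu4NF removes the triethylsilyl group together with the benzyl group on silicon. The fallback comes back at 13.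

3. Step 8. Initiation at the 1,1-disubstituted alkene and the electron-poor vinyl ketone may be slow, leading to intermolecular metathesis (oligomers) or catalyst decay before ring closure. The fallback sets out from 16 and changes the metathesis partner. Luche reduction (NaBH4, CeCl3·7H2O, MeOH, −78 °C) gives the allylic alcohol (1R,2S,3S)-2-[(1R)-1-hydroxy-3-methylbut-3-en-1-yl]-3-(1-hydroxyprop-2-en-1-yl)-3-methyl-1-(propan-2-yl)cyclopentan-1-ol F4, whose epimers at C5 are of no consequence. Ring-closing metathesis of this more reactive alkene with the same second-generation Grubbs catalyst gives (3R,3aS,4R,8aS)-6,8a-dimethyl-3-(propan-2-yl)-1,2,3,3a,4,5,8,8a-octahydroazulene-3,4,8-triol F5. MnO2 (CH2Cl2, rt) then oxidises only the allylic C5 hydroxyl. The fallback comes back at 17.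

**Further compounds**

F1 | step 4 | {[(3S)-3-[1-(benzyldimethylsilyl)ethenyl]-3-methylcyclopent-1-en-1-yl]oxy}trimethylsilane | C=C([Si](C)(C)Cc1ccccc1)[C@@]2(C)CCC(O[Si](C)(C)C)=C2
F2 | step 5 | (2S,3S)-3-[1-(benzyldimethylsilyl)ethenyl]-3-methyl-2-{(1R)-3-methyl-1-[(triethylsilyl)oxy]but-3-en-1-yl}cyclopentan-1-one | C=C([Si](C)(C)Cc1ccccc1)[C@@]2(C)CCC(=O)[C@@H]2[C@H](O[Si](CC)(CC)CC)CC(C)=C
F3 | step 5 | (1R,2S,3S)-3-[1-(benzyldimethylsilyl)ethenyl]-3-methyl-2-{(1R)-3-methyl-1-[(triethylsilyl)oxy]but-3-en-1-yl}-1-(propan-2-yl)cyclopentan-1-ol | C=C([Si](C)(C)Cc1ccccc1)[C@@]2(C)CC[C@@](O)(C(C)C)[C@@H]2[C@H](O[Si](CC)(CC)CC)CC(C)=C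
F4 | step 8 | (1R,2S,3S)-2-[(1R)-1-hydroxy-3-methylbut-3-en-1-yl]-3-(1-hydroxyprop-2-en-1-yl)-3-methyl-1-(propan-2-yl)cyclopentan-1-ol (both C5 epimers) | C=CC(O)[C@@]1(C)CC[C@@](O)(C(C)C)[C@@H]1[C@H](O)CC(C)=C
F5 | step 8 | (3R,3aS,4R,8aS)-6,8a-dimethyl-3-(propan-2-yl)-1,2,3,3a,4,5,8,8a-octahydroazulene-3,4,8-triol (both C5 epimers) | O[C@@H]1CC(C)=CC(O)[C@@]2(C)CC[C@@](O)(C(C)C)[C@H]12
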